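Drimane numbering is used for the carbocycle throughout: ring A is C1–C5 plus C10, ring B is C5–C10, C11 is the benzylic methylene on C9, C4 carries the gem-dimethyl group, and C8 and C9 each carry a methyl group.

## The problem

The target is a 2-hydroxy-5-methoxy-1,4-benzoquinone joined through C11 to the quaternary carbon C9 of a rearranged drimane, a Δ5-octalin whose rings A and B share the C5–C10 bond. Three contiguous stereocentres have to be set: C8 (S), C9 (R, quaternary) and C10 (S), with the two methyl groups cis and the C9 methyl group trans to H-10. None of them is next to a functional group in the target. C9 cannot be corrected once formed, C10 is tied to C9 only through the ring fusion, and only C8 could be equilibrated, through a C7 carbonyl. The safest course is therefore one stereospecific event that converts alkene geometry into all three relative configurations. The decalin contains no heteroatom, so every activating group used to build it must be removed again without moving the trisubstituted C5=C6 alkene, which sits next to the quaternary C4 and can migrate under acid or on metal surfaces. The hydroxyquinone will not survive organometallic reagents, hydrides, radicals or strong acid (its enol OH can add to C5=C6), so it has to travel as an inert arene and be unveiled last, with its two oxygen substituents told apart. The feature that makes the key step possible is that ring B, with an oxygen placed on C7, is the imprint of a [4+2] adduct: C5–C6–C7–C8 is a 2-oxygenated diene, and C10=C9 is a dienophile whose β-carbon C9 already carries both final substituents. A carbonyl at C1 turns C10=C9 into an enone and makes C1–C4 a four-carbon tether, so rings A and B can close together through the C5–C10 and C8–C9 bonds.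

## Retrosynthesis

**Quinone to arene (28 to 27 to 26).** No carbon–carbon bond is cut. The hydroxyl and the two carbonyl oxygens of 28 are traced through the dimethoxyquinone 27 to the four methyl ethers of arene 26. A tetramethoxyarene is inert to every reagent used on the carbocycle, and its symmetry means oxidative demethylation can give only one quinone. The forward steps must spare the C5=C6 alkene and hydrolyse only the methoxy group next to the side chain.

**C7 methylene and C5=C6 (26 to 25 to 24 to 23).** The C7 methylene is traced to a carbonyl (dithiolane 25, enone 24), and the enone to the silyl enol ether 23 with hydrogen on C5. A cycloaddition leaves the ring-B alkene at C6=C7; oxidising the enol ether moves it to C5=C6 regiospecifically, because C5–H is the only β-hydrogen. This also erases C5, so its configuration never has to be controlled. The forward steps must not move the alkene and must leave C8 (α to the carbonyl) and C10 (γ) untouched.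

**C1 methylene (23 to 22 to 21 to 20).** The C1 methylene is traced to the C1 ketone of 20 by radical deoxygenation of the derived alcohol. This is done before the enone is made, not together with C7. In a 1-oxo-5-en-7-one, H-10 would be α to one carbonyl and γ to the other (a vinylogous 1,3-dicarbonyl), and the only link between C10 and C9 could be lost. The cost is three steps instead of a shared dithioketal removal.

**Key disconnection (20 to 19).** The C5–C10 and C8–C9 bonds are cut together, opening rings A and B to the acyclic trienone 19. Against an intermolecular cycloaddition, the tether fixes the regiochemistry and makes the quaternary carbon inside a six-membered transition-state ring. Against stepwise annulations, one step sets four centres from three alkene geometries. The forward reaction must be endo with respect to the tether and must choose one enone face.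

**C1–C10 bond (19 to 7 + 16).** The enone is cut at the acyl–alkenyl bond, giving alkenyl iodide 7 and Weinreb amide 16. Two enolisable enones in one chain could not be told apart, so the C7 ketone is converted into its silyl enol ether while C1 is still an ester-level carbon, and the C1 ketone is released only in the coupling. The two halves are of similar size.

**Fragment 1 (7 to 5 to 4 to 1 + 2).** The C9 methyl group and the C–I bond come from syn methyl-metallation of the terminal alkyne 5, which fixes the (E) geometry. The aryl–C11 bond comes from alkylation of lithiated 1 with the silyl-capped propargylic bromide 2, via 4; the silyl cap prevents allene formation.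

**Fragment 2 (16 to 15 to 14 to 12 + 13, and 12 to 8 + 9).** The C5=C6 bond comes from a Horner–Wadsworth–Emmons reaction of the neopentyl aldehyde 12 with ketophosphonate 13. The quaternary C4 comes from Michael addition of 2-methylpropanal 8 to methyl acrylate 9 (C3–C4 bond). Enol silylation (14 to 15) and ester-to-amide exchange (15 to 16) complete the fragment.

## Roads not taken

**Alternative 1:** Ring B is cut through C7–C8 and C9–C10. 6,6-Dimethyl-1-vinylcyclohexene A1 and (E)-2-methylbut-2-enal A2 would combine under a chiral oxazaborolidinium triflimide to give the decalin aldehyde A3, with C11 as a formyl group on C9.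
- Merits: ring A is bought, the alkene appears directly at C5=C6 so nothing has to be deoxygenated, and an α-methyl enal is the best-behaved substrate class for this catalyst family. Its formyl-exo mode places the C9 methyl group cis to C1, and the (E)-enal gives the cis dimethyl pattern.
- Weak points: the C9–C10 bond joins a ring-substituted diene terminus next to the C4 gem-dimethyl group to a fully substituted enal α-carbon, with no tether to help. The regiochemistry rests on the modest bias of a 1,2-dialkyl diene. The arene must then be attached by adding the di-ortho-substituted aryllithium 3 to the neopentyl aldehyde A3, and the benzylic hydroxyl removed next to the quaternary centre with C5=C6 present.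
- Comparison: this road is shorter and has better catalyst precedent. The chosen plan offers in return a ring-forming step whose regiochemistry is fixed by connectivity, a quaternary carbon formed intramolecularly, and an arene installed on a simple propyne before any hindered centre exists. It pays with three deoxygenation steps.

**Alternative 2:** C9–C10 is cut by a [3,3] shift. The δ-lactone A4 (ring oxygen on C6, which carries the dimethylcyclohexenyl group; carbonyl carbon on C9) would be converted into its silyl ketene acetal (LiN(iPr)2, Me3SiCl) and warmed. The Ireland–Claisen rearrangement would contract it to ring B and give acid A5, with C5=C6 in place and a carboxyl group where the C9 methyl group belongs.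
- Merits: the boat transition state enforced by the lactone transfers the C6 carbinol configuration (easily set by asymmetric reduction) to C9 and C10. The enolate geometry is fixed by the ring, and the alkene needs no later adjustment.
- Weak points: the quaternary carbon forms between a tetrasubstituted ketene acetal carbon and an alkene terminus flanked by the gem-dimethyl group. The 4,6-trans lactone needs its own stereocontrolled synthesis. The neopentyl carboxyl group must then be reduced to methyl at the most hindered position, which costs three or four steps.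
- Comparison: absolute configuration from a conventional carbinol centre is a real advantage over an untested catalyst–substrate pairing. The chosen plan offers in return that C9 emerges with both final substituents, that all centres come from alkene geometry in one step, and that its fragments are three and four steps from bulk chemicals.

**Alternative 3:** The quinone ring is cut instead of the decalin. The 4-hydroxy-4-(2-methoxyvinyl)cyclobutenone A6 would open on heating to a dienylketene that closes by 6π-electrocyclisation (Moore expansion) to hydroquinone A7, whose tert-butyl ether marks the future hydroxyl.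
- Merits: the 2-hydroxy-5-methoxy pattern is written into the precursor and does not depend on a selective hydrolysis.
- Weak points: the decalin problem is left unsolved. A6 has to be assembled on di-tert-butyl squarate A8 by adding the neopentyl lithium reagent A9, a carbanion next to the quaternary C9 that is hard to generate and slow to add. The thermolysis and the acidic ether cleavage both act on a molecule that already holds the acid-sensitive C5=C6 alkene.
- Comparison: for quinone regiochemistry this road is better. The chosen plan offers in return a commercial arene that brings all four oxygens at the start and a two-step unveiling, and this road would still need one of the other strategies for the carbocycle.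

Key step: step 9

Assumption 1: one enantiomer of the catalyst gives 20 in step 9. The facial sense for a tether-bound s-cis enone is not assigned in advance, and either enantiomer would be used in the same way.

Assumption 2: the hydride reduction in step 10 is not expected to be usefully stereoselective. Compounds 21 and 22 are carried as C1 epimer mixtures because this centre is removed in step 12.

## Route

Step 1
Reactants: 1 1,2,4,5-tetramethoxybenzene; 2 3-bromo-1-(trimethylsilyl)prop-1-yne
Product: 4 trimethyl[3-(2,3,5,6-tetramethoxyphenyl)prop-1-yn-1-yl]silane, via aryllithium 3 (not isolated)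
Conditions: n-BuLi, THF, 0 °C; CuI (10 mol %), then 2, −78 °C → rt
Reagents that add atoms: none
Why: Directed ortho-lithiation at the C–H flanked by two methoxy groups, then copper-catalysed SN2 alkylation by the propargylic bromide. The silyl cap blocks the SN2' (allene) pathway and removes the acidic alkyne hydrogen.

Step 2
Reactants: 4 trimethyl[3-(2,3,5,6-tetramethoxyphenyl)prop-1-yn-1-yl]silane
Product: 5 1,2,4,5-tetramethoxy-3-(prop-2-yn-1-yl)benzene
Conditions: K2CO3, MeOH, 0 °C → rt
Reagents that add atoms: none
Why: Base-catalysed methanolysis of the alkynyl–silicon bond (protodesilylation). Short exposure to a weak base at low temperature should leave the benzylic alkyne unisomerised.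

Step 3
Reactants: 5 1,2,4,5-tetramethoxy-3-(prop-2-yn-1-yl)benzene
Product: 7 3-[(E)-3-iodo-2-methylprop-2-en-1-yl]-1,2,4,5-tetramethoxybenzene, via alkenylalane 6 (not isolated)
Conditions: AlMe3 (3 equiv), Cp2ZrCl2 (0.25 equiv), CH2Cl2, 0 °C → rt; then I2, THF, −30 → 0 °C
Reagents that add atoms: trimethylaluminium, C[Al](C)C; iodine, II
Why: Zirconium-catalysed carboalumination (Negishi) adds methyl and aluminium syn, with methyl on the internal carbon. Iodinolysis of the C–Al bond retains geometry, so the iodide is (E) with the future C9 methyl group cis to iodine.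

Step 4
Reactants: 8 2-methylpropanal; 9 methyl acrylate
Product: 12 methyl 4,4-dimethyl-5-oxopentanoate, via enamine 10 (not isolated), via aminocyclobutane ester 11 (not isolated)
Conditions: pyrrolidine, toluene, reflux (−H2O); then 9, MeCN, reflux; then AcOH/H2O, rt
Reagents that add atoms: water, O
Why: Stork enamine Michael addition. The enamine of an α,α-disubstituted aldehyde adds to the acrylate to give a cyclobutane adduct, which opens on aqueous acid hydrolysis to the δ-oxo ester and creates the quaternary C4.

Step 5
Reactants: 12 methyl 4,4-dimethyl-5-oxopentanoate; 13 diethyl (2-oxobutyl)phosphonate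
Product: 14 methyl (E)-4,4-dimethyl-7-oxonon-5-enoate
Conditions: LiCl, DBU, MeCN, rt
Reagents that add atoms: none
Why: Horner–Wadsworth–Emmons olefination under Masamune–Roush conditions. The aldehyde cannot enolise and the stabilised ketophosphonate gives the (E)-enone; the mild base leaves the ester alone.

Step 6
Reactants: 14 methyl (E)-4,4-dimethyl-7-oxonon-5-enoate
Product: 15 methyl (5E,7Z)-7-[(tert-butyldimethylsilyl)oxy]-4,4-dimethylnona-5,7-dienoate
Conditions: TBSOTf, Et3N, CH2Cl2, −78 → 0 °C
Reagents that add atoms: tert-butyldimethylsilyl trifluoromethanesulfonate, CC(C)(C)[Si](C)(C)OS(=O)(=O)C(F)(F)F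
Why: Soft enolisation and O-silylation of the ethyl ketone. The γ-position is quaternary, so only the ethyl CH2 can be deprotonated, and silyl triflate with amine gives the (Z)-enol ether. The ester is not enolised under these conditions.

Step 7
Reactants: 15 methyl (5E,7Z)-7-[(tert-butyldimethylsilyl)oxy]-4,4-dimethylnona-5,7-dienoate
Product: 16 (5E,7Z)-7-[(tert-butyldimethylsilyl)oxy]-N-methoxy-N,4,4-trimethylnona-5,7-dienamide
Conditions: MeNHOMe·HCl, i-PrMgCl, THF, −20 → 0 °C
Reagents that add atoms: N,O-dimethylhydroxylamine hydrochloride, CNOC.Cl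
Why: Aminolysis of the ester by the chloromagnesium amide (Weinreb amide formation). The ester is the only electrophile left in the molecule, and a tert-butyldimethylsilyl enol ether is inert to magnesium amides at this temperature.

Step 8
Reactants: 7 3-[(E)-3-iodo-2-methylprop-2-en-1-yl]-1,2,4,5-tetramethoxybenzene; 16 (5E,7Z)-7-[(tert-butyldimethylsilyl)oxy]-N-methoxy-N,4,4-trimethylnona-5,7-dienamide
Product: 19 (2E,8E,10Z)-10-[(tert-butyldimethylsilyl)oxy]-2,7,7-trimethyl-1-(2,3,5,6-tetramethoxyphenyl)dodeca-2,8,10-trien-4-one, via alkenyllithium 17 (not isolated), via lithium hemiaminal alkoxide 18 (not isolated)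
Conditions: 7, t-BuLi (2 equiv), Et2O, −78 °C; then 16, −78 → −40 °C; pH 7 buffer
Reagents that add atoms: none
Why: Iodine–lithium exchange retains the alkene geometry. Acylation by the Weinreb amide stops at the chelated tetrahedral adduct 18, so the C1 ketone appears only on quenching, after the enol ether is in place. The product is kept cold and used at once.

Step 9
Reactants: 19 (2E,8E,10Z)-10-[(tert-butyldimethylsilyl)oxy]-2,7,7-trimethyl-1-(2,3,5,6-tetramethoxyphenyl)dodeca-2,8,10-trien-4-one
Product: 20 (4aR,7R,8R,8aR)-6-[(tert-butyldimethylsilyl)oxy]-4,4,7,8-tetramethyl-8-[(2,3,5,6-tetramethoxyphenyl)methyl]-3,4,4a,7,8,8a-hexahydronaphthalen-1(2H)-one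
Conditions: 1-(2-methylphenyl)-3,3-diphenyltetrahydro-1H,3H-pyrrolo[1,2-c][1,3,2]oxazaborole (20 mol %, the enantiomer that gives adduct 20 being chosen by trial), HN(SO2CF3)2 (18 mol %), CH2Cl2, −78 → −20 °C; Et3N quench
Reagents that add atoms: none
Why: Proposed new method: the N-protonated oxazaborolidine is expected to bind the C1 carbonyl of the s-cis enone at the lone pair syn to C2 and lower the LUMO of C10=C9, so that the 2-silyloxydiene adds in a normal-demand, asynchronous [4+2] cycloaddition in which the nucleophilic enol ether carbon C8 bonds to the β-carbon C9 ahead of C5–C10 closure. The closest known reaction types are the Lewis-acid-promoted intramolecular Diels–Alder reaction of 1,7,9-decatrien-3-ones carrying 2-silyloxydienes and the oxazaborolidinium-catalysed intermolecular addition of 2-silyloxydienes to enones; a tethered β,β-disubstituted enone under asymmetric catalysis has not been shown. Ring B closes as the cyclohexene formed by the two new bonds C5–C10 and C8–C9, and ring A closes in the same event as the six-membered ring made of the four-carbon tether C1–C4 and the C5–C10 bond. C9 is set by the (E)-enone, which keeps its methyl group cis to C1; C8 by the (Z)-enol ether, whose methyl group is the outside diene substituent and so ends cis to the endo groups; C10 and C5 by the tether-endo transition state, which gives the cis ring fusion. The step needs endo selectivity and addition to the C10 Re/C9 Si face: the first is favoured because the endo mode puts the small C9 methyl group, not the arylmethyl group, beneath the silyloxy-bearing C7, and the second is left to the catalyst, whose aryl substituent should screen the other face of the bound enone. The diene geometry also acts as a filter, since the minor (E)-enol ether carries an inside methyl group and should cyclise far more slowly.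

Step 10
Reactants: 20 (4aR,7R,8R,8aR)-6-[(tert-butyldimethylsilyl)oxy]-4,4,7,8-tetramethyl-8-[(2,3,5,6-tetramethoxyphenyl)methyl]-3,4,4a,7,8,8a-hexahydronaphthalen-1(2H)-one
Product: 21 (4aS,7R,8S,8aR)-6-[(tert-butyldimethylsilyl)oxy]-4,4,7,8-tetramethyl-8-[(2,3,5,6-tetramethoxyphenyl)methyl]-1,2,3,4,4a,7,8,8a-octahydronaphthalen-1-ol (both C1 epimers)
Conditions: LiAlH4, Et2O, −78 → 0 °C
Reagents that add atoms: none
Why: Hydride reduction of the ketone under cold, non-enolising conditions, so the cis-fused C10 centre α to the carbonyl is not epimerised. The silyl enol ether is inert to hydride, and the new carbinol centre is removed in step 12.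

Step 11
Reactants: 21 (4aS,7R,8S,8aR)-6-[(tert-butyldimethylsilyl)oxy]-4,4,7,8-tetramethyl-8-[(2,3,5,6-tetramethoxyphenyl)methyl]-1,2,3,4,4a,7,8,8a-octahydronaphthalen-1-ol (both C1 epimers)
Product: 22 O-[(4aS,7R,8S,8aR)-6-[(tert-butyldimethylsilyl)oxy]-4,4,7,8-tetramethyl-8-[(2,3,5,6-tetramethoxyphenyl)methyl]-1,2,3,4,4a,7,8,8a-octahydronaphthalen-1-yl] 1H-imidazole-1-carbothioate (both C1 epimers)
Conditions: 1,1'-thiocarbonyldiimidazole, DMAP (cat.), toluene, 80 °C
Reagents that add atoms: 1,1'-thiocarbonyldiimidazole, S=C(n1ccnc1)n1ccnc1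
Why: Thioacylation of a secondary alcohol, the first stage of a Barton–McCombie deoxygenation. The neutral conditions leave the silyl enol ether and the ring fusion untouched.

Step 12
Reactants: 22 O-[(4aS,7R,8S,8aR)-6-[(tert-butyldimethylsilyl)oxy]-4,4,7,8-tetramethyl-8-[(2,3,5,6-tetramethoxyphenyl)methyl]-1,2,3,4,4a,7,8,8a-octahydronaphthalen-1-yl] 1H-imidazole-1-carbothioate (both C1 epimers)
Product: 23 tert-butyldimethyl{[(1S,2R,4aS,8aR)-1,2,5,5-tetramethyl-1-[(2,3,5,6-tetramethoxyphenyl)methyl]-1,2,4a,5,6,7,8,8a-octahydronaphthalen-3-yl]oxy}silane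
Conditions: Bu3SnH, AIBN (cat.), toluene, 110 °C
Reagents that add atoms: none
Why: Barton–McCombie radical deoxygenation. The secondary C1 radical is reduced by the stannane faster than it can add to the distant enol ether or the arene. Both epimers of 22 converge on one product and no retained stereocentre is involved.

Step 13
Reactants: 23 tert-butyldimethyl{[(1S,2R,4aS,8aR)-1,2,5,5-tetramethyl-1-[(2,3,5,6-tetramethoxyphenyl)methyl]-1,2,4a,5,6,7,8,8a-octahydronaphthalen-3-yl]oxy}silane
Product: 24 (3R,4S,4aS)-3,4,8,8-tetramethyl-4-[(2,3,5,6-tetramethoxyphenyl)methyl]-4,4a,5,6,7,8-hexahydronaphthalen-2(3H)-one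
Conditions: Pd(OAc)2 (1.2 equiv), MeCN, 40 °C
Reagents that add atoms: none
Why: Saegusa–Ito oxidation. Divalent palladium forms the C6-bound enolate and β-hydride elimination can only take H-5, so the alkene moves to C5=C6 and the temporary C5 centre is erased. The neutral medium should leave C8 (pseudo-equatorial methyl) and C10 unchanged.

Step 14
Reactants: 24 (3R,4S,4aS)-3,4,8,8-tetramethyl-4-[(2,3,5,6-tetramethoxyphenyl)methyl]-4,4a,5,6,7,8-hexahydronaphthalen-2(3H)-one
Product: 25 (3'R,4'S,4a'S)-3',4',8',8'-tetramethyl-4'-[(2,3,5,6-tetramethoxyphenyl)methyl]-4',4a',5',6',7',8'-hexahydro-3'H-spiro[1,3-dithiolane-2,2'-naphthalene]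
Conditions: HSCH2CH2SH, BF3·OEt2, CH2Cl2, 0 °C → rt
Reagents that add atoms: ethane-1,2-dithiol, SCCS
Why: Lewis-acid-catalysed dithioketalisation of an enone, which keeps the alkene where it is (unlike O-ketalisation). The β-carbon C5 is fully substituted and next to C4, so conjugate addition of thiol is blocked, and the short cold reaction should outrun dienolisation toward C10.

Step 15
Reactants: 25 (3'R,4'S,4a'S)-3',4',8',8'-tetramethyl-4'-[(2,3,5,6-tetramethoxyphenyl)methyl]-4',4a',5',6',7',8'-hexahydro-3'H-spiro[1,3-dithiolane-2,2'-naphthalene]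
Product: 26 1,2,4,5-tetramethoxy-3-{[(1R,2S,8aS)-1,2,5,5-tetramethyl-1,2,3,5,6,7,8,8a-octahydronaphthalen-1-yl]methyl}benzene
Conditions: Raney Ni (W-2, deactivated in acetone), EtOH, 60 °C
Reagents that add atoms: none
Why: Mozingo reduction; nickel desulfurisation turns the dithioketal carbon into a methylene group. Nickel deactivated in acetone should spare the hindered trisubstituted alkene and the aryl ethers.

Step 16
Reactants: 26 1,2,4,5-tetramethoxy-3-{[(1R,2S,8aS)-1,2,5,5-tetramethyl-1,2,3,5,6,7,8,8a-octahydronaphthalen-1-yl]methyl}benzene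
Product: 27 2,5-dimethoxy-3-{[(1R,2S,8aS)-1,2,5,5-tetramethyl-1,2,3,5,6,7,8,8a-octahydronaphthalen-1-yl]methyl}cyclohexa-2,5-diene-1,4-dione
Conditions: (NH4)2Ce(NO3)6, MeCN/H2O, 0 °C
Reagents that add atoms: water, O
Why: Oxidative demethylation of a para-dimethoxyarene by tetravalent cerium, with water supplying the carbonyl oxygens. Either para pair gives the same quinone by symmetry, and the fast, cold oxidation should leave the alkene alone.

Step 17
Reactants: 27 2,5-dimethoxy-3-{[(1R,2S,8aS)-1,2,5,5-tetramethyl-1,2,3,5,6,7,8,8a-octahydronaphthalen-1-yl]methyl}cyclohexa-2,5-diene-1,4-dione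
Product: 28 2-hydroxy-5-methoxy-3-{[(1R,2S,8aS)-1,2,5,5-tetramethyl-1,2,3,5,6,7,8,8a-octahydronaphthalen-1-yl]methyl}cyclohexa-2,5-diene-1,4-dione
Conditions: KOH, MeOH/H2O, rt; then 1 M HCl, 0 °C
Reagents that add atoms: potassium hydroxide, [K+].[OH-]
Why: Addition–elimination of hydroxide at a vinylogous ester. The methoxy group flanked by the side chain is twisted out of conjugation, so its carbon is the more electrophilic, and the hydroxyquinone anion formed resists a second hydrolysis. The basic medium and a brief cold acidification protect the C5=C6 alkene.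

## Compound list

1 | 1,2,4,5-tetramethoxybenzene | COc1cc(OC)c(OC)cc1OC | starting material
2 | 3-bromo-1-(trimethylsilyl)prop-1-yne | C[Si](C)(C)C#CCBr | starting material
3 | (2,3,5,6-tetramethoxyphenyl)lithium | [Li]c1c(OC)c(OC)cc(OC)c1OC | intermediate
4 | trimethyl[3-(2,3,5,6-tetramethoxyphenyl)prop-1-yn-1-yl]silane | C[Si](C)(C)C#CCc1c(OC)c(OC)cc(OC)c1OC | intermediate
5 | 1,2,4,5-tetramethoxy-3-(prop-2-yn-1-yl)benzene | C#CCc1c(OC)c(OC)cc(OC)c1OC | intermediate
6 | dimethyl[(E)-2-methyl-3-(2,3,5,6-tetramethoxyphenyl)prop-1-en-1-yl]alumane | C[Al](C)/C=C(\C)Cc1c(OC)c(OC)cc(OC)c1OC | intermediate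
7 | 3-[(E)-3-iodo-2-methylprop-2-en-1-yl]-1,2,4,5-tetramethoxybenzene | I/C=C(\C)Cc1c(OC)c(OC)cc(OC)c1OC | intermediate
8 | 2-methylpropanal | CC(C)C=O | starting material
9 | methyl acrylate | C=CC(=O)OC | starting material
10 | 1-(2-methylprop-1-en-1-yl)pyrrolidine | CC(C)=CN1CCCC1 | intermediate
11 | methyl 3,3-dimethyl-2-(pyrrolidin-1-yl)cyclobutane-1-carboxylate (racemic diastereomer mixture) | COC(=O)C1CC(C)(C)C1N1CCCC1 | intermediate
12 | methyl 4,4-dimethyl-5-oxopentanoate | COC(=O)CCC(C)(C)C=O | intermediate
13 | diethyl (2-oxobutyl)phosphonate | CCC(=O)CP(=O)(OCC)OCC | starting material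
14 | methyl (E)-4,4-dimethyl-7-oxonon-5-enoate | CCC(=O)/C=C/C(C)(C)CCC(=O)OC | intermediate
15 | methyl (5E,7Z)-7-[(tert-butyldimethylsilyl)oxy]-4,4-dimethylnona-5,7-dienoate | C/C=C(O[Si](C)(C)C(C)(C)C)/C=C/C(C)(C)CCC(=O)OC | intermediate
16 | (5E,7Z)-7-[(tert-butyldimethylsilyl)oxy]-N-methoxy-N,4,4-trimethylnona-5,7-dienamide | C/C=C(O[Si](C)(C)C(C)(C)C)/C=C/C(C)(C)CCC(=O)N(C)OC | intermediate
17 | [(E)-2-methyl-3-(2,3,5,6-tetramethoxyphenyl)prop-1-en-1-yl]lithium | [Li]/C=C(\C)Cc1c(OC)c(OC)cc(OC)c1OC | intermediate
18 | lithium (2E,8E,10Z)-10-[(tert-butyldimethylsilyl)oxy]-4-[methoxy(methyl)amino]-2,7,7-trimethyl-1-(2,3,5,6-tetramethoxyphenyl)dodeca-2,8,10-trien-4-olate (racemic) | C/C=C(O[Si](C)(C)C(C)(C)C)/C=C/C(C)(C)CCC(O[Li])(N(C)OC)/C=C(\C)Cc1c(OC)c(OC)cc(OC)c1OC | intermediate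
19 | (2E,8E,10Z)-10-[(tert-butyldimethylsilyl)oxy]-2,7,7-trimethyl-1-(2,3,5,6-tetramethoxyphenyl)dodeca-2,8,10-trien-4-one | C/C=C(O[Si](C)(C)C(C)(C)C)/C=C/C(C)(C)CCC(=O)/C=C(\C)Cc1c(OC)c(OC)cc(OC)c1OC | intermediate
20 | (4aR,7R,8R,8aR)-6-[(tert-butyldimethylsilyl)oxy]-4,4,7,8-tetramethyl-8-[(2,3,5,6-tetramethoxyphenyl)methyl]-3,4,4a,7,8,8a-hexahydronaphthalen-1(2H)-one (cis-fused) | COc1cc(OC)c(OC)c(C[C@@]2(C)[C@@H]3C(=O)CCC(C)(C)[C@@H]3C=C(O[Si](C)(C)C(C)(C)C)[C@@H]2C)c1OC | intermediate
21 | (4aS,7R,8S,8aR)-6-[(tert-butyldimethylsilyl)oxy]-4,4,7,8-tetramethyl-8-[(2,3,5,6-tetramethoxyphenyl)methyl]-1,2,3,4,4a,7,8,8a-octahydronaphthalen-1-ol (both C1 epimers) | COc1cc(OC)c(OC)c(C[C@@]2(C)[C@@H]3C(O)CCC(C)(C)[C@@H]3C=C(O[Si](C)(C)C(C)(C)C)[C@@H]2C)c1OC | intermediate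
22 | O-[(4aS,7R,8S,8aR)-6-[(tert-butyldimethylsilyl)oxy]-4,4,7,8-tetramethyl-8-[(2,3,5,6-tetramethoxyphenyl)methyl]-1,2,3,4,4a,7,8,8a-octahydronaphthalen-1-yl] 1H-imidazole-1-carbothioate (both C1 epimers) | COc1cc(OC)c(OC)c(C[C@@]2(C)[C@@H]3C(OC(=S)n4ccnc4)CCC(C)(C)[C@@H]3C=C(O[Si](C)(C)C(C)(C)C)[C@@H]2C)c1OC | intermediate
23 | tert-butyldimethyl{[(1S,2R,4aS,8aR)-1,2,5,5-tetramethyl-1-[(2,3,5,6-tetramethoxyphenyl)methyl]-1,2,4a,5,6,7,8,8a-octahydronaphthalen-3-yl]oxy}silane | COc1cc(OC)c(OC)c(C[C@@]2(C)[C@@H]3CCCC(C)(C)[C@@H]3C=C(O[Si](C)(C)C(C)(C)C)[C@@H]2C)c1OC | intermediate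
24 | (3R,4S,4aS)-3,4,8,8-tetramethyl-4-[(2,3,5,6-tetramethoxyphenyl)methyl]-4,4a,5,6,7,8-hexahydronaphthalen-2(3H)-one | COc1cc(OC)c(OC)c(C[C@@]2(C)[C@@H]3CCCC(C)(C)C3=CC(=O)[C@@H]2C)c1OC | intermediate
25 | (3'R,4'S,4a'S)-3',4',8',8'-tetramethyl-4'-[(2,3,5,6-tetramethoxyphenyl)methyl]-4',4a',5',6',7',8'-hexahydro-3'H-spiro[1,3-dithiolane-2,2'-naphthalene] | COc1cc(OC)c(OC)c(C[C@@]2(C)[C@@H]3CCCC(C)(C)C3=CC4(SCCS4)[C@@H]2C)c1OC | intermediate
26 | 1,2,4,5-tetramethoxy-3-{[(1R,2S,8aS)-1,2,5,5-tetramethyl-1,2,3,5,6,7,8,8a-octahydronaphthalen-1-yl]methyl}benzene | COc1cc(OC)c(OC)c(C[C@@]2(C)[C@@H]3CCCC(C)(C)C3=CC[C@@H]2C)c1OC | intermediate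
27 | 2,5-dimethoxy-3-{[(1R,2S,8aS)-1,2,5,5-tetramethyl-1,2,3,5,6,7,8,8a-octahydronaphthalen-1-yl]methyl}cyclohexa-2,5-diene-1,4-dione | COC1=CC(=O)C(OC)=C(C[C@@]2(C)[C@@H]3CCCC(C)(C)C3=CC[C@@H]2C)C1=O | intermediate
28 | 2-hydroxy-5-methoxy-3-{[(1R,2S,8aS)-1,2,5,5-tetramethyl-1,2,3,5,6,7,8,8a-octahydronaphthalen-1-yl]methyl}cyclohexa-2,5-diene-1,4-dione | COC1=CC(=O)C(O)=C(C[C@@]2(C)[C@@H]3CCCC(C)(C)C3=CC[C@@H]2C)C1=O | target

## Step count and least certain steps

Total step count: 17 (three for fragment 1, four for fragment 2, ten from their union to the target).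
Longest linear sequence: 14 steps (steps 4–17, from 2-methylpropanal and methyl acrylate).

**Step 9 (key step, proposed new method).** Three things may go wrong. The trisubstituted enone may be activated too weakly, so that protodesilylation of the dienol ether by the acidic catalyst, or a stepwise Mukaiyama–Michael addition that stops before ring closure, overtakes the cycloaddition. The catalyst may discriminate poorly between the enone faces, because the tether forces an s-cis enone that the usual binding picture does not cover. The uncatalysed racemic cyclisation may also compete. The fallback, which uses known chemistry, sets out from 19. Stoichiometric Me2AlCl (CH2Cl2, −78 → −20 °C), a Lewis acid of the kind already used for silyloxydiene trienones, should give the racemic cis-fused adduct, that is 20 together with its mirror image, (4aS,7S,8S,8aS)-6-[(tert-butyldimethylsilyl)oxy]-4,4,7,8-tetramethyl-8-[(2,3,5,6-tetramethoxyphenyl)methyl]-3,4,4a,7,8,8a-hexahydronaphthalen-1(2H)-one F1. The enantiomers are then separated by preparative chromatography on a cellulose tris(3,5-dimethylphenylcarbamate) phase, and the route is rejoined at 20.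

**Step 15 (with step 14).** Migration of the C5=C6 alkene on the nickel surface, partial saturation, or dienolisation toward C10 under BF3 in the preceding step would each degrade the only remaining functional group or the C10 centre; allylic dithioketals are the classic case of this. The fallback sets out from 24 and avoids both sulfur and nickel. NaBH4 with CeCl3·7H2O (MeOH, −40 °C) should give (3R,4S,4aS)-3,4,8,8-tetramethyl-4-[(2,3,5,6-tetramethoxyphenyl)methyl]-2,3,4,4a,5,6,7,8-octahydronaphthalen-2-ol F8 as a C2 epimer mixture. Acetylation (Ac2O, pyridine, DMAP) gives (3R,4S,4aS)-3,4,8,8-tetramethyl-4-[(2,3,5,6-tetramethoxyphenyl)methyl]-2,3,4,4a,5,6,7,8-octahydronaphthalen-2-yl acetate F9. Pd(PPh3)4 with LiBHEt3 in THF then delivers hydride to the less hindered C7 end of the allylpalladium intermediate and returns the route at 26.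

**Step 13.** Palladation of a tert-butyldimethylsilyl enol ether next to the C4 gem-dimethyl group may be slow, and loss of the silyl group to give the saturated C7 ketone would then compete and forfeit the regiochemical information. The fallback sets out from 23. PhSeCl (CH2Cl2, −78 °C) reacts with the enol ether regiospecifically at C6 to give (3R,4S,4aR,8aR)-3,4,8,8-tetramethyl-1-(phenylselanyl)-4-[(2,3,5,6-tetramethoxyphenyl)methyl]octahydronaphthalen-2(1H)-one F7 as a C1 epimer mixture. Oxidation with H2O2 and pyridine and syn elimination of the selenoxide toward H-5 return the route at 24.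

**Step 8.** The alkenyllithium may act as a base, deprotonating the amide α-CH2 or shifting a benzylic proton onto its own carbanion. The trienone may also begin to cyclise without catalyst during isolation, which would feed racemic material into step 9. The fallback sets out from 16 and 7. i-Bu2AlH (THF, −78 °C) reduces 16 to (5E,7Z)-7-[(tert-butyldimethylsilyl)oxy]-4,4-dimethylnona-5,7-dienal F5. A Nozaki–Hiyama–Kishi coupling of 7 with F5 (CrCl2, NiCl2 cat., DMF, rt) gives (2E,8E,10Z)-10-[(tert-butyldimethylsilyl)oxy]-2,7,7-trimethyl-1-(2,3,5,6-tetramethoxyphenyl)dodeca-2,8,10-trien-4-ol F6, racemic at the carbinol. Oxidation with MnO2 (CH2Cl2, 0 °C) returns the route at 19.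

**Step 3.** The four methoxy groups may tie up AlMe3, and the doubly activated benzylic–propargylic CH2 invites metallation or allene formation, so conversion or regiochemistry of the carbometallation may suffer. The fallback sets out from 1 and moves the carbometallation to a substrate without the arene. Prop-2-yn-1-ol F2 is carboaluminated and iodinated under the same conditions to (E)-3-iodo-2-methylprop-2-en-1-ol F3. CBr4 and PPh3 convert it into (E)-3-bromo-1-iodo-2-methylprop-1-ene F4. The aryllithium 3 (from 1 as in step 1), with 10 mol % CuI at −78 °C, is then alkylated by F4 at the allylic carbon, and the route is rejoined at 7.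

## Further compounds

F1 | step 9 | (4aS,7S,8S,8aS)-6-[(tert-butyldimethylsilyl)oxy]-4,4,7,8-tetramethyl-8-[(2,3,5,6-tetramethoxyphenyl)methyl]-3,4,4a,7,8,8a-hexahydronaphthalen-1(2H)-one | COc1cc(OC)c(OC)c(C[C@]2(C)[C@H]3C(=O)CCC(C)(C)[C@H]3C=C(O[Si](C)(C)C(C)(C)C)[C@H]2C)c1OC
F2 | step 3 | prop-2-yn-1-ol | C#CCO
F3 | step 3 | (E)-3-iodo-2-methylprop-2-en-1-ol | OC/C(C)=C/I
F4 | step 3 | (E)-3-bromo-1-iodo-2-methylprop-1-ene | BrC/C(C)=C/I
F5 | step 8 | (5E,7Z)-7-[(tert-butyldimethylsilyl)oxy]-4,4-dimethylnona-5,7-dienal | C/C=C(O[Si](C)(C)C(C)(C)C)/C=C/C(C)(C)CCC=O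
F6 | step 8 | (2E,8E,10Z)-10-[(tert-butyldimethylsilyl)oxy]-2,7,7-trimethyl-1-(2,3,5,6-tetramethoxyphenyl)dodeca-2,8,10-trien-4-ol (racemic) | C/C=C(O[Si](C)(C)C(C)(C)C)/C=C/C(C)(C)CCC(O)/C=C(\C)Cc1c(OC)c(OC)cc(OC)c1OC
F7 | step 13 | (3R,4S,4aR,8aR)-3,4,8,8-tetramethyl-1-(phenylselanyl)-4-[(2,3,5,6-tetramethoxyphenyl)methyl]octahydronaphthalen-2(1H)-one (both C1 epimers) | COc1cc(OC)c(OC)c(C[C@@]2(C)[C@@H]3CCCC(C)(C)[C@@H]3C([Se]c4ccccc4)C(=O)[C@@H]2C)c1OC
F8 | step 15 | (3R,4S,4aS)-3,4,8,8-tetramethyl-4-[(2,3,5,6-tetramethoxyphenyl)methyl]-2,3,4,4a,5,6,7,8-octahydronaphthalen-2-ol (both C2 epimers) | COc1cc(OC)c(OC)c(C[C@@]2(C)[C@@H]3CCCC(C)(C)C3=CC(O)[C@@H]2C)c1OC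
F9 | step 15 | (3R,4S,4aS)-3,4,8,8-tetramethyl-4-[(2,3,5,6-tetramethoxyphenyl)methyl]-2,3,4,4a,5,6,7,8-octahydronaphthalen-2-yl acetate (both C2 epimers) | COc1cc(OC)c(OC)c(C[C@@]2(C)[C@@H]3CCCC(C)(C)C3=CC(OC(C)=O)[C@@H]2C)c1OC
A1 | alternative 1 | 1-ethenyl-6,6-dimethylcyclohex-1-ene | C=CC1=CCCCC1(C)C
A2 | alternative 1 | (E)-2-methylbut-2-enal | C/C=C(\C)C=O
A3 | alternative 1 | (1R,2S,8aR)-1,2,5,5-tetramethyl-1,2,3,5,6,7,8,8a-octahydronaphthalene-1-carbaldehyde | O=C[C@@]2(C)[C@@H]3CCCC(C)(C)C3=CC[C@@H]2C
A4 | alternative 2 | (4S,6R)-6-(6,6-dimethylcyclohex-1-en-1-yl)-4-methyl-3-[(2,3,5,6-tetramethoxyphenyl)methyl]oxan-2-one (both C3 epimers) | COc1cc(OC)c(OC)c(CC2C(=O)O[C@@H](C3=CCCCC3(C)C)C[C@@H]2C)c1OC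
A5 | alternative 2 | (1S,2S,8aR)-2,5,5-trimethyl-1-[(2,3,5,6-tetramethoxyphenyl)methyl]-1,2,3,5,6,7,8,8a-octahydronaphthalene-1-carboxylic acid | COc1cc(OC)c(OC)c(C[C@@]2(C(O)=O)[C@@H]3CCCC(C)(C)C3=CC[C@@H]2C)c1OC
A6 | alternative 3 | 3-tert-butoxy-4-hydroxy-4-[(Z)-2-methoxyethenyl]-2-{[(1R,2S,8aS)-1,2,5,5-tetramethyl-1,2,3,5,6,7,8,8a-octahydronaphthalen-1-yl]methyl}cyclobut-2-en-1-one (both C4 epimers) | CO/C=C\C1(O)C(OC(C)(C)C)=C(C[C@@]2(C)[C@@H]3CCCC(C)(C)C3=CC[C@@H]2C)C1=O
A7 | alternative 3 | 2-tert-butoxy-5-methoxy-3-{[(1R,2S,8aS)-1,2,5,5-tetramethyl-1,2,3,5,6,7,8,8a-octahydronaphthalen-1-yl]methyl}benzene-1,4-diol | COc1cc(O)c(OC(C)(C)C)c(C[C@@]2(C)[C@@H]3CCCC(C)(C)C3=CC[C@@H]2C)c1O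
A8 | alternative 3 | 3,4-di-tert-butoxycyclobut-3-ene-1,2-dione | CC(C)(C)OC1=C(OC(C)(C)C)C(=O)C1=O
A9 | alternative 3 | {[(1R,2S,8aS)-1,2,5,5-tetramethyl-1,2,3,5,6,7,8,8a-octahydronaphthalen-1-yl]methyl}lithium | [Li]C[C@@]2(C)[C@@H]3CCCC(C)(C)C3=CC[C@@H]2C
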